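**Strategy.** Everything rests on disconnecting the C3–C4 bond of ring A. The feature exploited is quaternary C4, which carries an axial methyl (C19) and an equatorial oxygenated carbon (C18): such a centre is what contraction of a ring one carbon larger delivers. The precursor is therefore a trans-fused bicycle in which ring B is fused to a seven-membered ring (C10–C1–C2–C3–C18–C4–C5) bearing a 4,18-epoxide anti to C20 and, on ring B, a C8–C9 enol triflate. A bulky aluminium Lewis acid makes the C18–C3 ring bond shift to C4; this single operation forms ring A, sets the C4 stereocentre and frees C18 as an aldehyde.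

Key step: step 6

**Remarks on the chemistry**
- Labdane numbering is used for all bicyclic compounds. The target SMILES is an ent-labdane (4S,5S,8S,9S,10R,13S): as conventionally drawn C20 points down, so the face anti to C20 is the β-face. Faces are therefore named "syn/anti to C20".
- The C9 oxygen is carried through the rearrangement as the C8–C9 enol triflate instead of a free ketone. Ring system, epoxide and migrating bond are unchanged; this removes a Lewis-basic, enolisable carbonyl from the key step, makes the later aldehyde reduction trivial, and saves a separate enolisation next to quaternary C10.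
- Assumption: methyl hydrogen (R)-3-methylglutarate is bought in high enantiomeric purity; it is the only source of the C13 configuration.

**Route**

Step 1
Reactants: 1 (S)-carvone; 2 iodomethane
Product: 4 6-methylcarvone (both C6 epimers), via carvone lithium dienolate 3 (not isolated)
Conditions: LiN(i-Pr)2 (1.1 equiv), THF, −78 °C; then MeI, −78 → 0 °C
Reagents that add atoms: iodomethane (2), CI
Why: Kinetic α′-deprotonation of the enone by LiN(i-Pr)2 gives the cross-conjugated dienolate, which is C-methylated by SN2 attack on MeI (enolate alkylation); the C6 configuration formed here is irrelevant because this centre is re-enolised in step 2.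

Step 2
Reactants: 4 6-methylcarvone; 5 5-iodopent-1-ene
Product: 7 6-methyl-6-(pent-4-enyl)carvone, via 6-methylcarvone lithium dienolate 6 (not isolated)
Conditions: LiN(i-Pr)2 (1.2 equiv), THF, −78 → 0 °C; then DMPU (3 equiv), 5 (1.5 equiv), −78 °C → rt
Reagents that add atoms: 5-iodopent-1-ene (5), C=CCCCI
Why: Enolate alkylation that creates the quaternary carbon (C10 in labdane numbering): to avoid A(1,2) strain with the enolate methyl the C5 isopropenyl group sits pseudo-axial and blocks its own face, so the primary iodide is attacked from the opposite face, which puts the pentenyl chain trans and the future C20 methyl cis to isopropenyl.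

Step 3
Reactants: 7 6-methyl-6-(pent-4-enyl)carvone
Product: 9 trienyl triflate, via C8–C9 lithium enolate 8 (not isolated)
Conditions: LiBH(s-Bu)3 (1.1 equiv), THF, −78 °C; then PhNTf2 (1.2 equiv), −78 °C → rt; aq NH4Cl
Reagents that add atoms: N-phenylbis(trifluoromethanesulfonimide), O=S(=O)(N(c1ccccc1)S(=O)(=O)C(F)(F)F)C(F)(F)F
Why: Conjugate reduction by the hindered borohydride, which adds hydride to the unsubstituted β-carbon of the α-methyl enone, gives only the C8–C9 enolate, and its O-sulfonylation by PhNTf2 (reductive enol triflation) fixes the C9 oxygen as a robust coupling handle without creating a stereocentre.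

Step 4
Reactants: 9 trienyl triflate
Product: 10 A-homo diene triflate
Conditions: second-generation Grubbs catalyst RuCl2(=CHPh)(H2IMes)(PCy3) (5 mol %), CH2Cl2 (5 mM), 40 °C
Reagents that add atoms: none
Why: Ring-closing olefin metathesis: the ruthenium carbene forms at the monosubstituted pentenyl terminus and closes onto the 1,1-disubstituted isopropenyl group with loss of ethene, and because the two arms are trans-diequatorial on C5 and C10 the trisubstituted cycloheptene is formed as the trans-fused bicycle while the electron-poor enol triflate olefin does not take part.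

Step 5
Reactants: 10 A-homo diene triflate
Product: 11 4,18-epoxide (oxygen anti to C20)
Conditions: mCPBA (1.1 equiv), NaHCO3, CH2Cl2, 0 °C
Reagents that add atoms: 3-chloroperoxybenzoic acid, OOC(=O)c1cccc(Cl)c1
Why: Prilezhaev epoxidation of the only electron-rich olefin (the enol triflate double bond is deactivated): in the chair cycloheptene the pseudo-axial C20 methyl lies directly over one face of C4=C18, so the peracid adds from the face of 5-H and sets C4 and C18 together with the oxygen anti to C20.

Step 6
Reactants: 11 4,18-epoxide
Product: 12 ring-contracted C18 aldehyde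
Conditions: MeAl(OAr)2 (Ar = 4-bromo-2,6-di-tert-butylphenyl; 2.2 equiv, made from AlMe3 and 2 ArOH in CH2Cl2, rt), CH2Cl2, −78 → −40 °C; 1 M HCl
Reagents that add atoms: none
Why: Coordination of the oxophilic, very bulky aluminium aryloxide to the epoxide oxygen weakens the C4–O bond at the tertiary carbon, and the ring bond C18–C3 migrates to C4 on the side opposite the breaking bond while C18 becomes the carbonyl carbon of the aluminium-bound aldehyde (Meinwald rearrangement, here a ring-contracting 1,2-alkyl shift). The closest known reaction type is the Lewis-acid-promoted contraction of 1-methylcycloalkene oxides to 1-methylcycloalkanecarbaldehydes with bulky methylaluminium bis(aryloxides). Ring A is closed not by cyclisation of a chain but by a suprafacial 1,2-shift through a three-centre transition state that forms C3–C4 and turns the seven-membered ring into the six-membered one. The only new stereocentre, quaternary C4, is fixed by the epoxide configuration from step 5 together with invertive (anti) migration: oxygen leaves from the face anti to C20 and C3 enters from the C20 face, so the formyl carbon C18 ends equatorial and the C19 methyl axial. The step needs C3 migration in preference to the C18 hydride shift (which would give the A-homo 18-ketone) and to a C5 hydride shift; the bulk of the aryloxide ligands around the C18–O–Al unit disfavours the rotamer required for hydride migration, the low temperature keeps ionisation and migration concerted, and 5-H sits on the same face as the departing oxygen where it cannot displace it from the rear. The enol triflate is not Lewis basic, so the reagent is not diverted.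

Step 7
Reactants: 12 ring-contracted C18 aldehyde
Product: 13 C18 alcohol
Conditions: NaBH4, MeOH/THF, 0 °C
Reagents that add atoms: none
Why: Borohydride reduction of the neopentyl aldehyde to the primary alcohol; the enol triflate and quaternary C4 are unaffected.

Step 8
Reactants: 13 C18 alcohol
Product: 14 C18 benzyl ether
Conditions: 2-benzyloxy-1-methylpyridinium triflate (2 equiv), MgO, PhCF3, 85 °C
Reagents that add atoms: 2-benzyloxy-1-methylpyridinium trifluoromethanesulfonate, C[n+]1ccccc1OCc1ccccc1.[O-]S(=O)(=O)C(F)(F)F
Why: Benzyl transfer from the 2-benzyloxypyridinium salt under neutral thermal conditions (Dudley benzylation), which protects the hindered neopentyl alcohol without generating an alkoxide that could attack the sulfonyl group of the enol triflate.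

Step 9
Reactants: 15 methyl hydrogen (R)-3-methylglutarate
Product: 17 (4S)-4-methyloxan-2-one, via (S)-5-hydroxy-3-methylpentanoic acid 16 (not isolated)
Conditions: LiBH4 (2.5 equiv), THF, 0 °C → rt; 2 M HCl; then TsOH (cat.), toluene, 80 °C
Reagents that add atoms: none
Why: Chemoselective borohydride reduction: LiBH4 reduces the methyl ester but leaves the lithium carboxylate, and acid then lactonises the hydroxy acid, so the former acid carbon is kept as the future C15 and the untouched stereocentre ends up as (S)-C13 of the target.

Step 10
Reactants: 17 (4S)-4-methyloxan-2-one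
Product: 19 methyl (3R)-5-iodo-3-methylpentanoate, via trimethylsilyl 5-iodo-3-methylpentanoate 18 (not isolated)
Conditions: Me3SiI (1.3 equiv), CH2Cl2, rt; then MeOH, rt → 40 °C
Reagents that add atoms: iodotrimethylsilane, C[Si](C)(C)I; methanol, CO
Why: Lactone cleavage by iodotrimethylsilane (silylation of the carbonyl oxygen, then SN2 attack of iodide at the O–CH2 carbon) followed by methanolysis and in situ acid-catalysed esterification of the silyl ester gives the ω-iodo ester; the stereocentre is two carbons away from either reacting site.

Step 11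
Reactants: 14 C18 benzyl ether; 19 methyl (3R)-5-iodo-3-methylpentanoate
Product: 21 coupled Δ8 methyl ester, via alkylzinc iodide 20 (not isolated)
Conditions: 19 (1.6 equiv), Zn dust (activated with BrCH2CH2Br/Me3SiCl), LiCl, THF, 40 °C; then 14, PdCl2(dppf) (5 mol %), THF/DMA, 60 °C
Reagents that add atoms: none
Why: Negishi sp3–sp2 cross-coupling: zinc inserts into the primary C–I bond without harming the ester, zerovalent palladium adds oxidatively to the C9–OTf bond, and transmetallation followed by reductive elimination from the wide-bite-angle dppf complex forms C9–C11 faster than β-hydride elimination; no stereocentre is touched.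

Step 12
Reactants: 21 coupled Δ8 methyl ester
Product: 22 Δ8 C15 alcohol
Conditions: LiAlH4, THF, 0 °C; H2O, 15% NaOH
Reagents that add atoms: none
Why: Hydride reduction of the methyl ester to the C15 primary alcohol; the benzyl ether and the tetrasubstituted olefin are inert to LiAlH4.

Step 13
Reactants: 22 Δ8 C15 alcohol
Product: 24 8,15-diol, via C8 alkylborane 23 (not isolated)
Conditions: BH3·SMe2 (5 equiv), THF, 0 °C → rt; then 3 M NaOH, 30% H2O2, 0 → 45 °C
Reagents that add atoms: hydrogen peroxide, OO
Why: Hydroboration–oxidation of the tetrasubstituted olefin: after the hydroxyl has been capped as a borate, borane adds syn with boron on C8 (C9 is shielded by quaternary C10) from the face anti to the axial C20 methyl, and oxidation with retention gives 9-H and 8-OH cis on that face, i.e. the C9 side chain equatorial and syn to C20 and the C8 hydroxyl equatorial with C17 axial.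

Step 14
Reactants: 24 8,15-diol; 25 benzyl hydrogen malonate
Product: 26 O15 benzyl malonate
Conditions: 25 (1.05 equiv), DCC (1.1 equiv), DMAP (0.1 equiv), CH2Cl2, 0 °C
Reagents that add atoms: benzyl hydrogen malonate (25), OC(=O)CC(=O)OCc1ccccc1
Why: Steglich esterification (carbodiimide activation, DMAP acyl transfer): the unhindered primary C15 hydroxyl is acylated, whereas the hindered tertiary C8 hydroxyl does not react at 0 °C with one equivalent of acid.

Step 15
Reactants: 26 O15 benzyl malonate
Product: 27 target CNP0324566.1
Conditions: H2 (1 atm), Pd/C (10 wt %), EtOAc, rt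
Reagents that add atoms: none
Why: Palladium-catalysed hydrogenolysis cleaves the benzyl ester and the benzyl ether in the same operation under neutral conditions, which leave the malonic half-ester, the tertiary alcohol and all stereocentres untouched.

**Compound list**

1 | (S)-carvone, (5S)-2-methyl-5-(prop-1-en-2-yl)cyclohex-2-en-1-one | CC(=C)[C@@H]1CC(=O)C(C)=CC1 | starting material
2 | iodomethane | CI | starting material
3 | lithium dienolate of 1 (O–C1=C6, C2=C3 retained) | [Li+].[O-]C1=C[C@@H](C(C)=C)CC=C1C | intermediate (not isolated)
4 | 6-methylcarvone, (5S)-2,6-dimethyl-5-(prop-1-en-2-yl)cyclohex-2-en-1-one, both C6 epimers | CC1=CC[C@H](C(C)=C)C(C)C1=O | intermediate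
5 | 5-iodopent-1-ene | C=CCCCI | starting material
6 | lithium dienolate of 4 | [Li+].[O-]C1=C(C)[C@@H](C(C)=C)CC=C1C | intermediate (not isolated)
7 | (5R,6R)-2,6-dimethyl-6-(pent-4-en-1-yl)-5-(prop-1-en-2-yl)cyclohex-2-en-1-one (pentenyl trans, 6-methyl cis to isopropenyl) | O=C1C(C)=CC[C@H](C(C)=C)[C@@]1(C)CCCC=C | intermediate
8 | lithium (5R,6R)-2,6-dimethyl-6-(pent-4-en-1-yl)-5-(prop-1-en-2-yl)cyclohex-1-en-1-olate | [Li+].[O-]C1=C(C)CC[C@H](C(C)=C)[C@@]1(C)CCCC=C | intermediate (not isolated)
9 | (5R,6R)-2,6-dimethyl-6-(pent-4-en-1-yl)-5-(prop-1-en-2-yl)cyclohex-1-en-1-yl trifluoromethanesulfonate | FC(F)(F)S(=O)(=O)OC1=C(C)CC[C@H](C(C)=C)[C@@]1(C)CCCC=C | intermediate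
10 | A-homo diene triflate: trans-fused bicyclo[5.4.0]undecadiene; seven-membered ring C10–C1–C2–C3–C18=C4(CH3)–C5; ring B with C8(CH3)=C9–OTf; C20 methyl on C10; 5-H anti to C20 | CC1=C(OS(=O)(=O)C(F)(F)F)[C@]2(C)CCCC=C(C)[C@H]2CC1 | intermediate
11 | 4,18-epoxide of 10, oxygen anti to C20 and cis to 5-H (substrate of the key step) | CC1=C(OS(=O)(=O)C(F)(F)F)[C@]2(C)CCC[C@@H]3O[C@]3(C)[C@H]2CC1 | intermediate
12 | ring-contracted aldehyde: trans-decalin, C4 with axial CH3 (C19, syn to C20) and equatorial CHO (C18), C8(CH3)=C9–OTf (product of the key step) | CC1=C(OS(=O)(=O)C(F)(F)F)[C@]2(C)CCC[C@](C)(C=O)[C@H]2CC1 | intermediate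
13 | 18-alcohol of 12 (equatorial CH2OH on C4) | CC1=C(OS(=O)(=O)C(F)(F)F)[C@]2(C)CCC[C@](C)(CO)[C@H]2CC1 | intermediate
14 | 18-O-benzyl ether of 13 | CC1=C(OS(=O)(=O)C(F)(F)F)[C@]2(C)CCC[C@](C)(COCc3ccccc3)[C@H]2CC1 | intermediate
15 | methyl hydrogen (R)-3-methylglutarate, (3R)-5-methoxy-3-methyl-5-oxopentanoic acid | C[C@H](CC(=O)O)CC(=O)OC | starting material
16 | (3S)-5-hydroxy-3-methylpentanoic acid | C[C@H](CC(=O)O)CCO | intermediate (not isolated)
17 | (4S)-4-methyloxan-2-one | C[C@@H]1CC(=O)OCC1 | intermediate
18 | trimethylsilyl (3R)-5-iodo-3-methylpentanoate | C[C@H](CC(=O)O[Si](C)(C)C)CCI | intermediate (not isolated)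
19 | methyl (3R)-5-iodo-3-methylpentanoate | C[C@H](CC(=O)OC)CCI | intermediate
20 | [(3R)-5-methoxy-3-methyl-5-oxopentyl]zinc iodide | C[C@H](CC(=O)OC)CC[Zn]I | intermediate (not isolated)
21 | methyl (13S)-18-benzyloxy-ent-labd-8-en-15-oate (C8=C9 tetrasubstituted, side chain on C9) | CC1=C(CC[C@H](C)CC(=O)OC)[C@]2(C)CCC[C@](C)(COCc3ccccc3)[C@H]2CC1 | intermediate
22 | (13S)-18-benzyloxy-ent-labd-8-en-15-ol | CC1=C(CC[C@H](C)CCO)[C@]2(C)CCC[C@](C)(COCc3ccccc3)[C@H]2CC1 | intermediate
23 | C8 alkylborane of 22 (BH2 on C8 anti to C20, 9-H cis to it, O15 as O–BH2) | C[C@H](CCOB)CC[C@H]1[C@]2(C)CCC[C@](C)(COCc3ccccc3)[C@H]2CC[C@]1(C)B | intermediate (not isolated)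
24 | (13S)-18-benzyloxy-ent-labdane-8,15-diol (8-OH equatorial and anti to C20, C9 side chain equatorial) | C[C@H](CCO)CC[C@H]1[C@]2(C)CCC[C@](C)(COCc3ccccc3)[C@H]2CC[C@]1(C)O | intermediate
25 | benzyl hydrogen malonate, 3-(benzyloxy)-3-oxopropanoic acid | OC(=O)CC(=O)OCc1ccccc1 | starting material
26 | benzyl [(13S)-18-benzyloxy-8-hydroxy-ent-labdan-15-yl] malonate | C[C@H](CCOC(=O)CC(=O)OCc1ccccc1)CC[C@H]1[C@]2(C)CCC[C@](C)(COCc3ccccc3)[C@H]2CC[C@]1(C)O | intermediate
27 | CNP0324566.1, (13S)-8,18-dihydroxy-ent-labdan-15-yl hydrogen malonate (4S,5S,8S,9S,10R,13S) | C[C@H](CCOC(=O)CC(=O)O)CC[C@H]1[C@]2(C)CCC[C@](C)(CO)[C@H]2CC[C@]1(C)O | target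

**Step count and risks**

Total step count: 15 (13 in the main line, 2 for the side-chain iodide). Longest linear sequence: 13 steps (steps 1–8 and 11–15 from (S)-carvone).

Steps most likely to fail:

1. Step 6. The C18 hydride may migrate instead of C3, giving the ring-retained A-homo ketone, or stereospecificity may be partly lost if the C4–O bond ionises before C3 moves. Fallback, setting out from 10 and returning at 12: dihydroxylation of the C4=C18 olefin of 10 with OsO4 (cat.)/NMO on the face anti to C20 gives the cis-4,18-diol F1. Trimethyl orthoformate/PPTS converts it into the cyclic methyl orthoformate F2. BF3·OEt2 at −78 °C then opens the derived dioxolanylium ion at tertiary C4 with the same anti shift of C3 and releases aldehyde 12 (orthoester-mediated pinacol rearrangement). The leaving group is now a formate held in a five-membered ring instead of an aluminium alkoxide on an epoxide.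

2. Step 13. Borane may add only sluggishly to the tetrasubstituted C8=C9 bond, with boron ending partly on C9 or migrating on warming. Fallback, setting out from 22 and returning at 24: photo-oxygenation of 22 (O2, tetraphenylporphyrin, hν, CH2Cl2, 0 °C) is a singlet-oxygen ene reaction in which oxygen bonds to the less hindered C8 anti to C20 and a C11 hydrogen, geminal to the bulky C10, is abstracted. It gives the 8-hydroperoxy-9(11)-ene F3, which PPh3 reduces to the tertiary allylic alcohol F4. Hydroxyl-directed hydrogenation with [Ir(cod)(PCy3)(py)]PF6 and H2 then delivers hydrogen to C9 from the face of the 8-OH and gives 24.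

3. Step 11. Oxidative addition at the tetrasubstituted enol triflate beside quaternary C10 may be slow, so that protodezincation or β-hydride elimination competes. Fallback, setting out from 19 (with 14) and returning at 21: E2 elimination of HI from 19 (DBU, toluene, 80 °C) gives methyl (3R)-3-methylpent-4-enoate F5. Anti-Markovnikov hydroboration with 9-BBN gives the B-alkyl-9-BBN F6, which is coupled with 14 under B-alkyl Suzuki–Miyaura conditions (PdCl2(dppf), AsPh3, Cs2CO3, DMF/THF/H2O, 60 °C) to give 21.

**Further compounds**

F1 | step 6 | cis-4,18-diol of 10, both hydroxyls anti to C20 | CC1=C(OS(=O)(=O)C(F)(F)F)[C@]2(C)CCC[C@H](O)[C@](C)(O)[C@H]2CC1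
F2 | step 6 | cyclic methyl orthoformate (2-methoxy-1,3-dioxolane) of F1, both epimers at the orthoester carbon | CC1=C(OS(=O)(=O)C(F)(F)F)[C@]2(C)CCC[C@@H]3OC(OC)O[C@]3(C)[C@H]2CC1
F3 | step 13 | (13S)-18-benzyloxy-8-hydroperoxy-ent-labd-9(11)-en-15-ol, OOH anti to C20 | C[C@H](CCO)CC=C1[C@]2(C)CCC[C@](C)(COCc3ccccc3)[C@H]2CC[C@]1(C)OO
F4 | step 13 | (13S)-18-benzyloxy-ent-labd-9(11)-ene-8,15-diol, 8-OH anti to C20 | C[C@H](CCO)CC=C1[C@]2(C)CCC[C@](C)(COCc3ccccc3)[C@H]2CC[C@]1(C)O
F5 | step 11 | methyl (3R)-3-methylpent-4-enoate | C[C@H](CC(=O)OC)C=C
F6 | step 11 | methyl (3S)-5-(9-borabicyclo[3.3.1]nonan-9-yl)-3-methylpentanoate | C[C@H](CC(=O)OC)CCB1C2CCCC1CCC2
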